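**Plan**

1. Numbering: 1,2-dioxolane O1–O2–C3–C4–C5; C3 carries CH3 and CH2CO2H, C5 carries CH3 and CH2CH(CH3)(CH2)8Ph. The peroxy-bearing, fully substituted C5 and the oxygenated C3 are 1,3-related across C4, which is the spacing of the two C–O carbons of an oxetane, so C5–O1 can be made by H2O2 opening a 2,2,4-trisubstituted oxetane at its tertiary carbon.
2. Retrosynthetic cuts, in order: C3–CH2CO2H (peroxycarbenium ion + ketene thioacetal), O2–C3 (peroxy-hemiketal), C5–O1 (oxetane + H2O2), the oxetane O–C bond at the secondary carbon, C3–CH3 (Grignard), C5–CH3 and C4–C3 (carboalumination/formaldehyde), CH2–C5 (acetylide), and the CH2–CH2 bond joining the chiral C4 unit to the phenylheptyl chain.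
3. Forward: the chain is built linearly; the oxetane is the first ring (step 9) and is opened in step 10; the dioxolane, the only ring of the target, closes in step 13 by addition of O–O–H to the ketone; the acid arm comes last.
4. Stereochemistry: the side-chain methyl centre comes from (S)-3-bromo-2-methylpropan-1-ol; C5 is set by Sharpless epoxidation (L-(+)-diethyl tartrate) and inverted once in the oxetane opening; C3 arises by capture of a planar peroxycarbenium ion and the wanted epimer is separated.

Key step: step 10

Remark: the carbinol carbon made in step 7 ends as the C3 ketone/ketal carbon, so 14–17, 19 and 20 are carried as pairs of epimers at that carbon and 24 as a pair of C3 epimers; their SMILES leave that centre open.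

**Route**

Step 1
Reactants: 1 (S)-3-bromo-2-methylpropan-1-ol; 2 (7-bromoheptyl)benzene
Product: 5 (R)-2-methyl-10-phenyldecan-1-ol, via Grignard reagent 3 (not isolated), via chloromagnesium alkoxide 4 (not isolated)
Conditions: 2 (1.3 equiv), Mg, THF, 45 °C; separately 1, MeMgCl (1.0 equiv), THF, −78 °C; then 3, Li2CuCl4 (0.03 equiv), −78 → 0 °C; sat. aq. NH4Cl
Reagents that add atoms: none
Why: Kochi-type copper-catalysed coupling of a primary alkyl Grignard reagent with a primary alkyl bromide, the hydroxyl being masked in the flask as its magnesium alkoxide, and the stereocentre is a spectator whose descriptor alone changes from S to R.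

Step 2
Reactants: 5 (R)-2-methyl-10-phenyldecan-1-ol
Product: 6 (R)-2-methyl-10-phenyldecyl 4-methylbenzenesulfonate
Conditions: TsCl (1.3 equiv), Et3N (2 equiv), DMAP (0.1 equiv), CH2Cl2, 0 °C → rt
Reagents that add atoms: 4-methylbenzenesulfonyl chloride, Cc1ccc(cc1)S(=O)(=O)Cl
Why: Routine tosylation of an unhindered primary alcohol in which no bond to the stereocentre is touched.

Step 3
Reactants: 6 (R)-2-methyl-10-phenyldecyl 4-methylbenzenesulfonate; 7 lithium acetylide ethylenediamine complex
Product: 8 (R)-4-methyl-12-phenyldodec-1-yne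
Conditions: LiC≡CH·H2NCH2CH2NH2 (2 equiv), DMSO, 15 °C → rt
Reagents that add atoms: none
Why: SN2 alkylation of lithium acetylide in DMSO, a standard homologation of β-methyl-branched primary tosylates in which substitution outruns elimination.

Step 4
Reactants: 8 (R)-4-methyl-12-phenyldodec-1-yne
Product: 11 (2E,5R)-3,5-dimethyl-13-phenyltridec-2-en-1-ol, via alkenylalane 9 (not isolated), via lithium alkenylaluminate 10 (not isolated)
Conditions: Me3Al (2.5 equiv), Cp2ZrCl2 (0.25 equiv), CH2Cl2, 0 °C → rt; volatiles removed; n-BuLi (1.1 equiv), hexane/THF, −78 → 0 °C; (CH2O)n (4 equiv), rt; aq. HCl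
Reagents that add atoms: trimethylaluminium, C[Al](C)C; formaldehyde (as paraformaldehyde), C=O
Why: Negishi zirconium-catalysed carboalumination adds CH3 and Al syn across the terminal alkyne with the methyl on the internal carbon, and hydroxymethylation of the derived aluminate proceeds with retention at the alkenyl carbon, which fixes the E geometry.

Step 5
Reactants: 11 (2E,5R)-3,5-dimethyl-13-phenyltridec-2-en-1-ol
Product: 12 [(2S,3S)-3-methyl-3-[(2R)-2-methyl-10-phenyldecyl]oxiran-2-yl]methanol
Conditions: Ti(OiPr)4 (0.10 equiv), L-(+)-diethyl tartrate (0.12 equiv), t-BuOOH (2 equiv, anhydrous), 4 Å molecular sieves, CH2Cl2, −20 °C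
Reagents that add atoms: tert-butyl hydroperoxide, CC(C)(C)OO
Why: Sharpless asymmetric epoxidation, in which L-(+)-diethyl tartrate directs oxygen to the alkene face that gives the (2S,3S)-epoxide of an E-3-methylalk-2-en-1-ol (the geraniol pattern), so that reagent control sets the tertiary C–O stereocentre independently of the remote C5 methyl group.

Step 6
Reactants: 12 [(2S,3S)-3-methyl-3-[(2R)-2-methyl-10-phenyldecyl]oxiran-2-yl]methanol
Product: 13 (2R,3S)-3-methyl-3-[(2R)-2-methyl-10-phenyldecyl]oxirane-2-carbaldehyde
Conditions: TEMPO (0.1 equiv), PhI(OAc)2 (1.2 equiv), CH2Cl2, rt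
Reagents that add atoms: none
Why: TEMPO/PhI(OAc)2 (oxoammonium) oxidation takes a primary alcohol to the aldehyde without base or strong acid, conditions under which the trisubstituted epoxide should persist (the descriptor at C2 changes only through ligand priorities).

Step 7
Reactants: 13 (2R,3S)-3-methyl-3-[(2R)-2-methyl-10-phenyldecyl]oxirane-2-carbaldehyde
Product: 14 1-[(2S,3S)-3-methyl-3-[(2R)-2-methyl-10-phenyldecyl]oxiran-2-yl]ethan-1-ol
Conditions: MeMgBr (1.5 equiv), THF, −78 °C; sat. aq. NH4Cl
Reagents that add atoms: methylmagnesium bromide, C[Mg]Br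
Why: Grignard addition to an aldehyde, which at −78 °C in THF is far faster than attack on the epoxide, and the new carbinol centre is formed without control because it is oxidised to the ketone in step 12.

Step 8
Reactants: 14 1-[(2S,3S)-3-methyl-3-[(2R)-2-methyl-10-phenyldecyl]oxiran-2-yl]ethan-1-ol
Product: 15 (4S,6R)-4,6-dimethyl-14-phenyltetradecane-2,4-diol
Conditions: NaAlH2(OCH2CH2OMe)2 (3 equiv), THF, 0 °C → rt; aq. potassium sodium tartrate
Reagents that add atoms: none
Why: Hydroxyl-directed reduction of a 2,3-epoxy alcohol, in which the alkoxyaluminate delivers hydride intramolecularly to the epoxide carbon next to the carbinol (the only non-quaternary one), giving the 1,3-diol and leaving the tertiary C–O bond and its S configuration intact.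

Step 9
Reactants: 15 (4S,6R)-4,6-dimethyl-14-phenyltetradecane-2,4-diol
Product: 17 (2S)-2,4-dimethyl-2-[(2R)-2-methyl-10-phenyldecyl]oxetane, via secondary monomesylate 16 (not isolated)
Conditions: MsCl (1.05 equiv), Et3N (1.5 equiv), THF, −20 °C; then KOtBu (3 equiv), 0 → 40 °C
Reagents that add atoms: none
Why: Selective mesylation of the secondary hydroxyl followed by intramolecular Williamson etherification (4-exo-tet) by the tertiary potassium alkoxide, a standard oxetane synthesis from 1,3-diols in which the tertiary stereocentre is retained because its C–O bond is never broken.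

Step 10
Reactants: 17 (2S)-2,4-dimethyl-2-[(2R)-2-methyl-10-phenyldecyl]oxetane; 18 hydrogen peroxide
Product: 19 (4R,6R)-4-hydroperoxy-4,6-dimethyl-14-phenyltetradecan-2-ol
Conditions: 18 (10 equiv, dried ca. 2 M solution in Et2O), Me3SiOTf (0.2 equiv), Et2O, −78 → −20 °C; aq. NaHCO3
Reagents that add atoms: none
Why: Me3SiOTf (or the triflic acid it releases with H2O2) activates the oxetane oxygen, and H2O2 attacks the tertiary carbon from the side opposite the departing oxygen in a loose, ion-pair-like SN2 transition state driven by release of ring strain, so the C–OOH bond forms with inversion. The closest known reaction type is the Lewis-acid-promoted perhydrolysis of substituted oxetanes and epoxides at the more substituted carbon. No ring is closed; the four-membered ring is opened. The new peroxy-bearing stereocentre (C4 of 19, C5 of the target) is controlled by the configuration of the oxetane carbon, which goes back to the Sharpless epoxidation and is turned from S to R. The step needs regioselectivity for the tertiary over the secondary C–O bond, which the better charge stabilisation at the fully substituted carbon should secure, and it needs substitution with inversion to win over free-cation pathways (loss of configuration, elimination, attack by product hydroperoxide), which low temperature, the ether solvent and the large excess of H2O2 are meant to secure.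

Step 11
Reactants: 19 (4R,6R)-4-hydroperoxy-4,6-dimethyl-14-phenyltetradecan-2-ol
Product: 20 (4R,6R)-4-[(2-methoxypropan-2-yl)peroxy]-4,6-dimethyl-14-phenyltetradecan-2-ol
Conditions: 2-methoxypropene (1.2 equiv), pyridinium p-toluenesulfonate (0.05 equiv), CH2Cl2, −20 → 0 °C
Reagents that add atoms: 2-methoxypropene, COC(C)=C
Why: Acid-catalysed addition of the hydroperoxide to an enol ether (monoperoxyketal protection), the more acidic and α-effect-enhanced O–O–H being expected to trap the oxocarbenium ion ahead of the hindered secondary hydroxyl when about one equivalent is used at low temperature.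

Step 12
Reactants: 20 (4R,6R)-4-[(2-methoxypropan-2-yl)peroxy]-4,6-dimethyl-14-phenyltetradecan-2-ol
Product: 21 (4R,6R)-4-[(2-methoxypropan-2-yl)peroxy]-4,6-dimethyl-14-phenyltetradecan-2-one
Conditions: Dess–Martin periodinane (1.5 equiv), pyridine (4 equiv), CH2Cl2, 0 °C → rt
Reagents that add atoms: none
Why: Dess–Martin oxidation of a secondary alcohol under pyridine buffering, mild non-metallic conditions that a peroxyketal should tolerate and that avoid base-induced β-elimination of the peroxide from the new ketone.

Step 13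
Reactants: 21 (4R,6R)-4-[(2-methoxypropan-2-yl)peroxy]-4,6-dimethyl-14-phenyltetradecan-2-one
Product: 24 (5R)-3-methoxy-3,5-dimethyl-5-[(2R)-2-methyl-10-phenyldecyl]-1,2-dioxolane, via hydroperoxy ketone 22 (not isolated), via dioxolanol 23 (not isolated)
Conditions: p-TsOH·H2O (0.1 equiv), MeOH, rt
Reagents that add atoms: methanol, CO
Why: Acid-catalysed transketalisation in methanol frees the hydroperoxide, which adds to the ketone (5-exo-trig hemiketalisation forming O2–C3 and the dioxolane ring), and the 1,2-dioxolan-3-ol is then etherified through its peroxycarbenium ion as in a Fischer-type ketal exchange, C5 being untouched.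

Step 14
Reactants: 25 S-ethyl ethanethioate
Product: 27 1-(ethylsulfanyl)-1-[(trimethylsilyl)oxy]ethene, via lithium thioester enolate 26 (not isolated)
Conditions: LiN(iPr)2 (1.05 equiv), THF, −78 °C; Me3SiCl (1.2 equiv), −78 °C → rt; distillation
Reagents that add atoms: chlorotrimethylsilane, C[Si](C)(C)Cl
Why: Kinetic enolisation of the thioester and O-silylation of the lithium enolate, the usual preparation of ketene silyl thioacetals for Mukaiyama chemistry.

Step 15
Reactants: 24 (5R)-3-methoxy-3,5-dimethyl-5-[(2R)-2-methyl-10-phenyldecyl]-1,2-dioxolane; 27 1-(ethylsulfanyl)-1-[(trimethylsilyl)oxy]ethene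
Product: 28 S-ethyl 2-[(3R,5R)-3,5-dimethyl-5-[(2R)-2-methyl-10-phenyldecyl]-1,2-dioxolan-3-yl]ethanethioate
Conditions: 27 (2 equiv), TiCl4 (1.1 equiv), CH2Cl2, −78 °C; H2O quench; chromatographic separation of the C3 epimers
Reagents that add atoms: none
Why: Mukaiyama-type addition of a ketene silyl acetal to the peroxycarbenium ion formed when TiCl4 ionises the methoxy ketal, a known C–C bond formation of 3-alkoxy-1,2-dioxolanes, in which C3 is created on a planar cation differentiated only by the remote C5 substituents, so that both epimers are expected and the (3R,5R) isomer (C3 and C5 methyl groups cis) is isolated by chromatography and assigned by NOE.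

Step 16
Reactants: 28 S-ethyl 2-[(3R,5R)-3,5-dimethyl-5-[(2R)-2-methyl-10-phenyldecyl]-1,2-dioxolan-3-yl]ethanethioate; 18 hydrogen peroxide
Product: 30 2-[(3R,5R)-3,5-dimethyl-5-[(2R)-2-methyl-10-phenyldecyl]-1,2-dioxolan-3-yl]acetic acid, via peroxy acid 29 (not isolated)
Conditions: LiOH·H2O (4 equiv), 30% aq. H2O2 (10 equiv), THF/H2O (3:1), 0 °C; 1 M HCl to pH 3
Reagents that add atoms: none
Why: Acyl substitution of the thioester by lithium hydroperoxide, a more nucleophilic and less basic reagent than hydroxide that should spare the β-peroxy carbonyl unit from retro-Michael ring opening, the transient peroxy acid being reduced in the flask by the liberated thiol and excess H2O2 with no stereocentre involved.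

**Compound list**

1 | (S)-3-bromo-2-methylpropan-1-ol | C[C@H](CBr)CO | starting material
2 | (7-bromoheptyl)benzene | BrCCCCCCCc1ccccc1 | starting material
3 | (7-phenylheptyl)magnesium bromide (not isolated) | Br[Mg]CCCCCCCc1ccccc1 | intermediate
4 | chloromagnesium (S)-3-bromo-2-methylpropan-1-olate (not isolated) | C[C@H](CBr)CO[Mg]Cl | intermediate
5 | (R)-2-methyl-10-phenyldecan-1-ol | C[C@H](CCCCCCCCc1ccccc1)CO | intermediate
6 | (R)-2-methyl-10-phenyldecyl 4-methylbenzenesulfonate | C[C@H](CCCCCCCCc1ccccc1)COS(=O)(=O)c1ccc(C)cc1 | intermediate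
7 | lithium acetylide ethylenediamine complex | [Li]C#C.NCCN | starting material
8 | (R)-4-methyl-12-phenyldodec-1-yne | C[C@H](CCCCCCCCc1ccccc1)CC#C | intermediate
9 | dimethyl[(1E,4R)-2,4-dimethyl-12-phenyldodec-1-en-1-yl]alumane (not isolated) | C[C@H](CCCCCCCCc1ccccc1)C/C(C)=C/[Al](C)C | intermediate
10 | lithium butyl(dimethyl)[(1E,4R)-2,4-dimethyl-12-phenyldodec-1-en-1-yl]aluminate (not isolated) | C[C@H](CCCCCCCCc1ccccc1)C/C(C)=C/[Al-](C)(C)CCCC.[Li+] | intermediate
11 | (2E,5R)-3,5-dimethyl-13-phenyltridec-2-en-1-ol | C[C@H](CCCCCCCCc1ccccc1)C/C(C)=C/CO | intermediate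
12 | [(2S,3S)-3-methyl-3-[(2R)-2-methyl-10-phenyldecyl]oxiran-2-yl]methanol | C[C@H](CCCCCCCCc1ccccc1)C[C@]1(C)O[C@H]1CO | intermediate
13 | (2R,3S)-3-methyl-3-[(2R)-2-methyl-10-phenyldecyl]oxirane-2-carbaldehyde | C[C@H](CCCCCCCCc1ccccc1)C[C@]1(C)O[C@H]1C=O | intermediate
14 | 1-[(2S,3S)-3-methyl-3-[(2R)-2-methyl-10-phenyldecyl]oxiran-2-yl]ethan-1-ol (both carbinol epimers) | C[C@H](CCCCCCCCc1ccccc1)C[C@]1(C)O[C@H]1C(C)O | intermediate
15 | (4S,6R)-4,6-dimethyl-14-phenyltetradecane-2,4-diol (both C2 epimers) | C[C@H](CCCCCCCCc1ccccc1)C[C@@](O)(C)CC(C)O | intermediate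
16 | (4S,6R)-4-hydroxy-4,6-dimethyl-14-phenyltetradecan-2-yl methanesulfonate (not isolated) | C[C@H](CCCCCCCCc1ccccc1)C[C@@](O)(C)CC(C)OS(C)(=O)=O | intermediate
17 | (2S)-2,4-dimethyl-2-[(2R)-2-methyl-10-phenyldecyl]oxetane (both C4 epimers) | C[C@H](CCCCCCCCc1ccccc1)C[C@@]1(C)CC(C)O1 | intermediate
18 | hydrogen peroxide | OO | starting material
19 | (4R,6R)-4-hydroperoxy-4,6-dimethyl-14-phenyltetradecan-2-ol (both C2 epimers) | C[C@H](CCCCCCCCc1ccccc1)C[C@](OO)(C)CC(C)O | intermediate
20 | (4R,6R)-4-[(2-methoxypropan-2-yl)peroxy]-4,6-dimethyl-14-phenyltetradecan-2-ol (both C2 epimers) | C[C@H](CCCCCCCCc1ccccc1)C[C@](OOC(C)(C)OC)(C)CC(C)O | intermediate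
21 | (4R,6R)-4-[(2-methoxypropan-2-yl)peroxy]-4,6-dimethyl-14-phenyltetradecan-2-one | C[C@H](CCCCCCCCc1ccccc1)C[C@](OOC(C)(C)OC)(C)CC(C)=O | intermediate
22 | (4R,6R)-4-hydroperoxy-4,6-dimethyl-14-phenyltetradecan-2-one (not isolated) | C[C@H](CCCCCCCCc1ccccc1)C[C@](OO)(C)CC(C)=O | intermediate
23 | (5R)-3,5-dimethyl-5-[(2R)-2-methyl-10-phenyldecyl]-1,2-dioxolan-3-ol (not isolated) | C[C@H](CCCCCCCCc1ccccc1)C[C@]1(C)CC(C)(O)OO1 | intermediate
24 | (5R)-3-methoxy-3,5-dimethyl-5-[(2R)-2-methyl-10-phenyldecyl]-1,2-dioxolane (both C3 epimers) | C[C@H](CCCCCCCCc1ccccc1)C[C@]1(C)CC(C)(OC)OO1 | intermediate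
25 | S-ethyl ethanethioate | CCSC(C)=O | starting material
26 | lithium 1-(ethylsulfanyl)ethen-1-olate (not isolated) | [Li+].[O-]C(=C)SCC | intermediate
27 | 1-(ethylsulfanyl)-1-[(trimethylsilyl)oxy]ethene | C=C(SCC)O[Si](C)(C)C | intermediate
28 | S-ethyl 2-[(3R,5R)-3,5-dimethyl-5-[(2R)-2-methyl-10-phenyldecyl]-1,2-dioxolan-3-yl]ethanethioate | C[C@H](CCCCCCCCc1ccccc1)C[C@]1(C)C[C@](C)(CC(=O)SCC)OO1 | intermediate
29 | 2-[(3R,5R)-3,5-dimethyl-5-[(2R)-2-methyl-10-phenyldecyl]-1,2-dioxolan-3-yl]ethaneperoxoic acid (not isolated) | C[C@H](CCCCCCCCc1ccccc1)C[C@]1(C)C[C@](C)(CC(=O)OO)OO1 | intermediate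
30 | 2-[(3R,5R)-3,5-dimethyl-5-[(2R)-2-methyl-10-phenyldecyl]-1,2-dioxolan-3-yl]acetic acid | C[C@H](CCCCCCCCc1ccccc1)C[C@]1(C)C[C@](C)(CC(=O)O)OO1 | target

**Step count and risks**

Total steps: 16 (15 in the main line plus the one-step preparation of ketene acetal 27).
Longest linear sequence: 15 steps (steps 1–13, 15 and 16).

Steps most likely to fail:

1. Step 10. The activated oxetane may ionise to a free tertiary cation before H2O2 arrives. That would erode the configuration at the peroxy carbon, give elimination to unsaturated alcohols, and let the product hydroperoxide alkylate on a second oxetane. Fallback: the route sets out again from alkyne 8 and forms the tertiary C–OO bond by radical chemistry, at the price of losing control at that carbon. Carboalumination as in step 4 (through 9 and 10) is quenched with acetaldehyde instead of formaldehyde to give (3E,6R)-4,6-dimethyl-14-phenyltetradec-3-en-2-ol F1. Isayama–Mukaiyama silylperoxidation (Co(acac)2, O2, Et3SiH, ClCH2CH2Cl, rt) places the peroxide at the tertiary carbon and gives (6R)-4,6-dimethyl-14-phenyl-4-[(triethylsilyl)peroxy]tetradecan-2-ol F2. Dess–Martin oxidation with pyridine gives the silylperoxy ketone F3 as both C4 epimers, which are diastereomers through the fixed C6 centre. Preparative HPLC should deliver (4R,6R)-4,6-dimethyl-14-phenyl-4-[(triethylsilyl)peroxy]tetradecan-2-one F4. p-TsOH in MeOH removes the silyl group and closes and ketalises the ring, so the route is rejoined at 24.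

2. Step 15. The peroxycarbenium ion offers little facial bias, so much of the material may end as the C3 epimer. TiCl4 may also cleave the O–O or the C5–O bond in competition with ionisation of the methoxy group. Fallback, from 24: the two-carbon arm is brought in as an allyl group under a milder Lewis acid and then degraded oxidatively. SnCl4 and allyltrimethylsilane (CH2Cl2, −78 °C) should give, after separation of the C3 epimers at this non-polar stage, (3S,5R)-3,5-dimethyl-5-[(2R)-2-methyl-10-phenyldecyl]-3-(prop-2-en-1-yl)-1,2-dioxolane F5. Ozonolysis (O3, CH2Cl2, −78 °C, then Me2S) gives 2-[(3R,5R)-3,5-dimethyl-5-[(2R)-2-methyl-10-phenyldecyl]-1,2-dioxolan-3-yl]acetaldehyde F6. Pinnick oxidation (NaClO2, NaH2PO4, 2-methylbut-2-ene, t-BuOH/H2O) returns to the route at 30. This does not remove the separation of epimers, which is inherent to a planar cation, but it avoids TiCl4 and the base-sensitive thioester.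

3. Step 11. Chemoselectivity may be lost: the secondary hydroxyl may also be ketalised, or the peroxyketal may transketalise intramolecularly to a seven-membered 1,2,4-trioxepane, and either event blocks the oxidation of step 12. Fallback, from 19: discrimination rests instead on the higher acidity of O–O–H in a silylation. t-BuMe2SiCl and imidazole (CH2Cl2, 0 °C, one equivalent) should give (4R,6R)-4-[(tert-butyldimethylsilyl)peroxy]-4,6-dimethyl-14-phenyltetradecan-2-ol F7. Dess–Martin oxidation with pyridine gives (4R,6R)-4-[(tert-butyldimethylsilyl)peroxy]-4,6-dimethyl-14-phenyltetradecan-2-one F8. HCl in MeOH cleaves the silyl peroxide and delivers 24 directly.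

**Further compounds**

F1 | step 10 | (3E,6R)-4,6-dimethyl-14-phenyltetradec-3-en-2-ol (both C2 epimers) | C[C@H](CCCCCCCCc1ccccc1)C/C(C)=C/C(C)O
F2 | step 10 | (6R)-4,6-dimethyl-14-phenyl-4-[(triethylsilyl)peroxy]tetradecan-2-ol (mixture at C2 and C4) | C[C@H](CCCCCCCCc1ccccc1)CC(C)(OO[Si](CC)(CC)CC)CC(C)O
F3 | step 10 | (6R)-4,6-dimethyl-14-phenyl-4-[(triethylsilyl)peroxy]tetradecan-2-one (both C4 epimers) | C[C@H](CCCCCCCCc1ccccc1)CC(C)(OO[Si](CC)(CC)CC)CC(C)=O
F4 | step 10 | (4R,6R)-4,6-dimethyl-14-phenyl-4-[(triethylsilyl)peroxy]tetradecan-2-one | C[C@H](CCCCCCCCc1ccccc1)C[C@](OO[Si](CC)(CC)CC)(C)CC(C)=O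
F5 | step 15 | (3S,5R)-3,5-dimethyl-5-[(2R)-2-methyl-10-phenyldecyl]-3-(prop-2-en-1-yl)-1,2-dioxolane | C[C@H](CCCCCCCCc1ccccc1)C[C@]1(C)C[C@](C)(CC=C)OO1
F6 | step 15 | 2-[(3R,5R)-3,5-dimethyl-5-[(2R)-2-methyl-10-phenyldecyl]-1,2-dioxolan-3-yl]acetaldehyde | C[C@H](CCCCCCCCc1ccccc1)C[C@]1(C)C[C@](C)(CC=O)OO1
F7 | step 11 | (4R,6R)-4-[(tert-butyldimethylsilyl)peroxy]-4,6-dimethyl-14-phenyltetradecan-2-ol (both C2 epimers) | C[C@H](CCCCCCCCc1ccccc1)C[C@](OO[Si](C)(C)C(C)(C)C)(C)CC(C)O
F8 | step 11 | (4R,6R)-4-[(tert-butyldimethylsilyl)peroxy]-4,6-dimethyl-14-phenyltetradecan-2-one | C[C@H](CCCCCCCCc1ccccc1)C[C@](OO[Si](C)(C)C(C)(C)C)(C)CC(C)=O
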